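The numbers of this flask were chosen freely; the flask was simulated.

The charge of solid substrate, 10 mM, stands far above the solubility of 0.54 mM, so the flask starts as a slurry.

    target ⇌ isomer of the product (K1 = 0.87, k1 = 0.0016 s⁻¹)
    solid substrate ⇌ starting material, rate k2*(cs2 - [starting material]) while solid is left; crystals form when [starting material] > cs2 (cs2 = 0.54 mM, k2 = 0.0077 s⁻¹)
    starting material ⇌ target (K3 = 0.97, k3 = 0.0067 s⁻¹)
    starting material → decomposition product (k4 = 3.2 × 10⁻⁵ s⁻¹)
    2 starting material → self-condensation product (k5 = 2.1 M⁻¹ s⁻¹)
    isomer of the product ⇌ starting material (k6 = 0.085 s⁻¹)

solid substrate 10 mM; time 2.5 h

- percent here means solid substrate units held: one self-condensation product counts as two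
- a step written with two of one species runs at k times the square of its concentration and takes two of it each time
- solid substrate is a solid; its amount is given per volume of the solution
- at the start none of the solid substrate is in solution
- what has only dissolved of solid substrate counts as not reacted
- starting material means what is dissolved; the solid is not counted in it
- run time (flask): 2.5 h

- how much target there is at 2.5 h, in percent of the solid substrate charged
- how much starting material there is at 2.5 h, in percent of the solid substrate charged
- amount of target if the flask were left three thousand times as long, in percent of the solid substrate charged

Target and the isomer of the product relax into each other with a half-life of 0.0560 h, and the isomer and starting material with 0.0737 min. Both are shorter than the run of 2.5 h, so the three dissolved species travel as one pool, with target at 0.97 times the starting material.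

But these exchanges move material within the pool and leave its total as it is. Its balance has dissolution coming in, slowing as starting material nears solubility, and decomposition and self-condensation going out. While solid is left, the pool stands still in a quasi-steady state, and the quadratic for that gives 0.435 mM, the plateau level: the dissolved starting material at which dissolution just pays for the two exits.

So this reckoning expects 4.35 % of starting material and 4.22 % of target. The plateau passes a drain of 8.09 × 10⁻⁴ mM s⁻¹, so, counted from a pool already full, the solid lasts 3.01 h, longer than the run. Both exits run one way, so target sinks towards nothing in the flask left far longer.

The forecast gives 4.22 %, 4.35 % and 0 %, with starting material where “dissolution balances the irreversible losses”.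

The flask gives 4.22 % of target, 4.35 % of starting material and 0 % when left long, and at 2.50 h the making of starting material over its using up stands at 1.00. Solid substrate there stands at 18.3 %, which the drain of 8.09 × 10⁻⁴ mM s⁻¹ would clear in a further 0.629 h. The same flask read at 10.0 h holds 0 % of solid substrate and 0.221 % of starting material, less than the plateau level of 4.35 %.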